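**Retrosynthetic overview**
- The target comes from a flavone carrying ring B as its bis-benzyl ether and a 5-methoxy group; one BCl3 operation frees the 2'-OH, 5'-OH and the chelated 5-OH.
- Ring C is the only ring formed: an amine-mediated 6-endo closure of an ortho-silyloxyaryl ynone, done in the same flask as the key step.
- Key bond C4–C3: carbene-catalysed umpolung. The ring A aldehyde becomes an acyl anion equivalent (Breslow intermediate) and attacks an alkynyl(phenyl)iodonium salt bearing ring B, so an aldehyde carbon and an iodonium-bound alkyne carbon, both electrophiles, are joined.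
- The ring A aldehyde comes from 3,4,5-trimethoxyphenol (ortho-formylation, bromination, methoxylation, silylation); the ring B iodonium salt comes from 2,5-dihydroxybenzaldehyde (benzylation, alkyne homologation, PhI(OH)OTs).
- Rings A and B are bought as benzenes; ring C is closed in the second-to-last step.

Assumption: the target has no stereocentre and no stereogenic double bond, so it is one achiral compound fully defined by the SMILES and no enantiomer question arises.

**Route**

Step 1
Reactants: 1 3,4,5-trimethoxyphenol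
Product: 2 2-hydroxy-4,5,6-trimethoxybenzaldehyde
Conditions: MgCl2, Et3N, (CH2O)n, MeCN, reflux; 1 M HCl work-up
Reagents that add atoms: paraformaldehyde (formaldehyde unit), C=O
Why: Magnesium-phenoxide-directed ortho-formylation (Casnati–Skattebøl) delivers formaldehyde only ortho to the OH, a second formaldehyde acts as hydride acceptor, and the two ortho carbons of 1 are equivalent, so one isomer forms.

Step 2
Reactants: 2 2-hydroxy-4,5,6-trimethoxybenzaldehyde
Product: 3 3-bromo-2-hydroxy-4,5,6-trimethoxybenzaldehyde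
Conditions: NBS, MeCN, 0 °C → rt
Reagents that add atoms: N-bromosuccinimide, O=C1CCC(=O)N1Br
Why: Electrophilic aromatic bromination at the single remaining ring C–H, which is ortho to the OH, ortho and para to methoxy groups and only meta to the aldehyde.

Step 3
Reactants: 3 3-bromo-2-hydroxy-4,5,6-trimethoxybenzaldehyde
Product: 4 2-hydroxy-3,4,5,6-tetramethoxybenzaldehyde
Conditions: NaOMe (excess), CuBr (20 mol %), MeOH–DMF, 110 °C, N2; 1 M HCl work-up
Reagents that add atoms: sodium methoxide, [Na+].[O-]C
Why: Copper-catalysed Ullmann-type methoxylation of an aryl bromide ortho to a phenoxide (the 5-bromovanillin to syringaldehyde reaction type), with the phenoxide shielding the aldehyde from Cannizzaro chemistry.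

Step 4
Reactants: 4 2-hydroxy-3,4,5,6-tetramethoxybenzaldehyde
Product: 5 2-[(tert-butyldimethylsilyl)oxy]-3,4,5,6-tetramethoxybenzaldehyde
Conditions: TBSCl, imidazole, DMF, rt
Reagents that add atoms: tert-butyldimethylsilyl chloride, CC(C)(C)[Si](C)(C)Cl
Why: Standard O-silylation; it masks the phenol, which would otherwise be alkynylated by the iodonium salt and would deactivate the aldehyde as its phenoxide in step 8.

Step 5
Reactants: 6 2,5-dihydroxybenzaldehyde
Product: 7 2,5-bis(benzyloxy)benzaldehyde
Conditions: BnBr, K2CO3, DMF, 60 °C, N2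
Reagents that add atoms: benzyl bromide, BrCc1ccccc1
Why: Williamson etherification of both phenols, run under nitrogen because the hydroquinone oxidises in base and air.

Step 6
Reactants: 7 2,5-bis(benzyloxy)benzaldehyde
Product: 8 1,4-bis(benzyloxy)-2-ethynylbenzene
Conditions: dimethyl (1-diazo-2-oxopropyl)phosphonate, K2CO3, MeOH–THF, 0 °C → rt
Reagents that add atoms: dimethyl (1-diazo-2-oxopropyl)phosphonate, CC(=O)C(=[N+]=[N-])P(=O)(OC)OC
Why: Ohira–Bestmann (Seyferth–Gilbert) homologation: methanolysis gives the diazophosphonate anion, which olefinates the aldehyde and loses N2, and the alkylidene carbene rearranges to the terminal alkyne.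

Step 7
Reactants: 8 1,4-bis(benzyloxy)-2-ethynylbenzene
Product: 9 {[2,5-bis(benzyloxy)phenyl]ethynyl}(phenyl)iodonium 4-methylbenzenesulfonate
Conditions: PhI(OH)OTs, 4 Å MS, CH2Cl2, −20 °C → rt, dark; precipitate with Et2O
Reagents that add atoms: [hydroxy(tosyloxy)iodo]benzene, Cc1ccc(cc1)S(=O)(=O)OI(O)c1ccccc1
Why: Koser–Stang alkynyliodonium synthesis, in which the terminal aryl alkyne replaces the hydroxy ligand on trivalent iodine with loss of water, and the non-fluorinated solvent at low temperature limits oxidation of the dialkoxyarene.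

Step 8
Reactants: 5 2-[(tert-butyldimethylsilyl)oxy]-3,4,5,6-tetramethoxybenzaldehyde; 9 {[2,5-bis(benzyloxy)phenyl]ethynyl}(phenyl)iodonium 4-methylbenzenesulfonate
Product: 13 2-[2,5-bis(benzyloxy)phenyl]-5,6,7,8-tetramethoxy-4H-chromen-4-one, via ynone 10 (not isolated), via silyl enaminone 11 (not isolated), via phenol enaminone 12 (not isolated)
Conditions: 2-(pentafluorophenyl)-6,7-dihydro-5H-pyrrolo[2,1-c][1,2,4]triazol-2-ium tetrafluoroborate (C11H7BF9N3, 20 mol %), iPr2NEt, toluene–CH2Cl2, −40 °C → rt; then Et2NH, EtOH, rt → 60 °C, same flask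
Reagents that add atoms: none
Why: Proposed new method: the carbene adds to the aldehyde of 5 to give a Breslow intermediate (acyl anion equivalent) that attacks the iodine-bearing acetylenic carbon of 9 (direct substitution, or β-addition then 1,2-shift) with loss of PhI and release of the carbene to give ynone 10, after which Et2NH adds in conjugate fashion (11), ethanol strips the acyl-activated aryl silyl ether (12) and the phenol closes 6-endo by addition–elimination with loss of Et2NH, so no aurone can form; the closest known reactions are the NHC-catalysed alkynylation of aryl aldehydes with alkynyl(aryl)iodonium salts and the amine-mediated cyclisation of ortho-silyloxyaryl ynones to chromones, and what is new is running them in one flask on a di-ortho-oxygenated aldehyde, which at least cannot self-couple by benzoin reaction.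

Step 9
Reactants: 13 2-[2,5-bis(benzyloxy)phenyl]-5,6,7,8-tetramethoxy-4H-chromen-4-one
Product: 15 2-(2,5-dihydroxyphenyl)-5-hydroxy-6,7,8-trimethoxy-4H-chromen-4-one, via debenzylated flavone 14 (not isolated)
Conditions: BCl3 (1 M in CH2Cl2, 6 equiv), C6HMe5, CH2Cl2, −78 → 0 °C; MeOH quench, aqueous work-up
Reagents that add atoms: none
Why: BCl3 with pentamethylbenzene as cation trap cleaves the aryl benzyl ethers at −78 °C, and on warming the boron chelate between the C4 carbonyl and the peri 5-methoxy group delivers chloride to that methyl only (chelation-controlled selective 5-O-demethylation of polymethoxyflavones), leaving the 6-, 7- and 8-methoxy groups.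

**Compound list**

1 | 3,4,5-trimethoxyphenol | COc1cc(O)cc(OC)c1OC | starting material
2 | 2-hydroxy-4,5,6-trimethoxybenzaldehyde | O=Cc1c(O)cc(OC)c(OC)c1OC | intermediate
3 | 3-bromo-2-hydroxy-4,5,6-trimethoxybenzaldehyde | O=Cc1c(O)c(Br)c(OC)c(OC)c1OC | intermediate
4 | 2-hydroxy-3,4,5,6-tetramethoxybenzaldehyde | O=Cc1c(O)c(OC)c(OC)c(OC)c1OC | intermediate
5 | 2-[(tert-butyldimethylsilyl)oxy]-3,4,5,6-tetramethoxybenzaldehyde | O=Cc1c(O[Si](C)(C)C(C)(C)C)c(OC)c(OC)c(OC)c1OC | intermediate
6 | 2,5-dihydroxybenzaldehyde | O=Cc1cc(O)ccc1O | starting material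
7 | 2,5-bis(benzyloxy)benzaldehyde | O=Cc1cc(OCc2ccccc2)ccc1OCc1ccccc1 | intermediate
8 | 1,4-bis(benzyloxy)-2-ethynylbenzene | C#Cc1cc(OCc2ccccc2)ccc1OCc1ccccc1 | intermediate
9 | {[2,5-bis(benzyloxy)phenyl]ethynyl}(phenyl)iodonium 4-methylbenzenesulfonate | Cc1ccc(cc1)S(=O)(=O)[O-].c1ccc(cc1)[I+]C#Cc1cc(OCc2ccccc2)ccc1OCc1ccccc1 | intermediate
10 | 3-[2,5-bis(benzyloxy)phenyl]-1-{2-[(tert-butyldimethylsilyl)oxy]-3,4,5,6-tetramethoxyphenyl}prop-2-yn-1-one | O=C(C#Cc1cc(OCc2ccccc2)ccc1OCc1ccccc1)c1c(O[Si](C)(C)C(C)(C)C)c(OC)c(OC)c(OC)c1OC | intermediate, not isolated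
11 | (2E)-3-[2,5-bis(benzyloxy)phenyl]-1-{2-[(tert-butyldimethylsilyl)oxy]-3,4,5,6-tetramethoxyphenyl}-3-(diethylamino)prop-2-en-1-one (drawn E; the geometry is lost on ring closure) | CCN(CC)/C(=C/C(=O)c1c(O[Si](C)(C)C(C)(C)C)c(OC)c(OC)c(OC)c1OC)c1cc(OCc2ccccc2)ccc1OCc1ccccc1 | intermediate, not isolated
12 | (2E)-3-[2,5-bis(benzyloxy)phenyl]-3-(diethylamino)-1-(2-hydroxy-3,4,5,6-tetramethoxyphenyl)prop-2-en-1-one | CCN(CC)/C(=C/C(=O)c1c(O)c(OC)c(OC)c(OC)c1OC)c1cc(OCc2ccccc2)ccc1OCc1ccccc1 | intermediate, not isolated
13 | 2-[2,5-bis(benzyloxy)phenyl]-5,6,7,8-tetramethoxy-4H-chromen-4-one | COc1c(OC)c(OC)c2c(=O)cc(-c3cc(OCc4ccccc4)ccc3OCc3ccccc3)oc2c1OC | intermediate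
14 | 2-(2,5-dihydroxyphenyl)-5,6,7,8-tetramethoxy-4H-chromen-4-one (held in the flask as its boron aryloxide) | COc1c(OC)c(OC)c2c(=O)cc(-c3cc(O)ccc3O)oc2c1OC | intermediate, not isolated
15 | 2-(2,5-dihydroxyphenyl)-5-hydroxy-6,7,8-trimethoxy-4H-chromen-4-one (5,2',5'-trihydroxy-6,7,8-trimethoxyflavone) | COc1c(OC)c(O)c2c(=O)cc(-c3cc(O)ccc3O)oc2c1OC | target

**Step count and risk**

Total steps: 9. Longest linear sequence: 6 (steps 1, 2, 3, 4, 8, 9); the ring B branch (steps 5, 6, 7) joins at step 8.

Most likely to fail, step 8: the aldehyde of 5 is flanked by two oxygen substituents and is electron-rich, so Breslow intermediate formation may be slow. The trivalent iodine salt may also oxidise the Breslow intermediate instead of alkynylating it. The fallback sets out from 5 and 8 and uses natural polarity. Alkyne 8 is deprotonated with n-BuLi in THF at −78 °C and added to aldehyde 5 to give racemic 3-[2,5-bis(benzyloxy)phenyl]-1-{2-[(tert-butyldimethylsilyl)oxy]-3,4,5,6-tetramethoxyphenyl}prop-2-yn-1-ol F1, quenched cold to avoid silyl migration. MnO2 in CH2Cl2 oxidises this to ynone 10, where it comes back to the route; 10 is then treated with Et2NH in EtOH as in the second stage of step 8.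

Second, step 7: an open-chain alkynyliodonium tosylate on an electron-rich aryl alkyne may be labile (tosylate addition, oxidation of the dialkoxyarene by the trivalent iodine reagent). The fallback sets out from 8. It is silylated (n-BuLi, TMSCl, THF, −78 °C) to {[2,5-bis(benzyloxy)phenyl]ethynyl}trimethylsilane F2. Treatment with 1-hydroxy-1,2-benziodoxol-3(1H)-one and TMSOTf in MeCN, then pyridine, gives the cyclic, bench-stable 1-{[2,5-bis(benzyloxy)phenyl]ethynyl}-1,2-benziodoxol-3(1H)-one F3. F3 replaces 9 as the electrophilic alkyne in the carbene-catalysed coupling with 5, losing 2-iodobenzoic acid, and comes back to the route at ynone 10.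

Third, step 3: the bromide is flanked by a phenoxide and a methoxy group, so copper-mediated methoxylation may give way to protodebromination. The fallback sets out from 2 and installs the oxygen by oxidation instead of substitution. 2-Iodoxybenzoic acid (IBX) in DMF oxidises the phenol at its one free ortho carbon to 2,3,4-trimethoxy-5,6-dioxocyclohexa-1,3-diene-1-carbaldehyde F4. Na2S2O4 in the work-up reduces this to 2,3-dihydroxy-4,5,6-trimethoxybenzaldehyde F5. NaH (2.1 equiv) in DMSO followed by MeI (1.0 equiv) methylates the dianion at the non-chelated 3-oxygen, and the sequence comes back to the route at 4.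

**Further compounds**

F1 | step 8 | 3-[2,5-bis(benzyloxy)phenyl]-1-{2-[(tert-butyldimethylsilyl)oxy]-3,4,5,6-tetramethoxyphenyl}prop-2-yn-1-ol (racemic) | OC(C#Cc1cc(OCc2ccccc2)ccc1OCc1ccccc1)c1c(O[Si](C)(C)C(C)(C)C)c(OC)c(OC)c(OC)c1OC
F2 | step 7 | {[2,5-bis(benzyloxy)phenyl]ethynyl}trimethylsilane | C[Si](C)(C)C#Cc1cc(OCc2ccccc2)ccc1OCc1ccccc1
F3 | step 7 | 1-{[2,5-bis(benzyloxy)phenyl]ethynyl}-1,2-benziodoxol-3(1H)-one | O=C1OI(C#Cc2cc(OCc3ccccc3)ccc2OCc2ccccc2)c2ccccc12
F4 | step 3 | 2,3,4-trimethoxy-5,6-dioxocyclohexa-1,3-diene-1-carbaldehyde | O=CC1=C(OC)C(OC)=C(OC)C(=O)C1=O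
F5 | step 3 | 2,3-dihydroxy-4,5,6-trimethoxybenzaldehyde | O=Cc1c(O)c(O)c(OC)c(OC)c1OC
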